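Its constants were drawn at random within sensible limits.

The precatalyst of this flask must first become catalyst, and the catalyst then turns substrate into target and other conformer into the isomer of the product.

substrate 2.0 M; precatalyst 4.0 mM; time 20 min

    substrate ⇌ other conformer (K1 = 0.43, k1 = 0.075 min⁻¹)
    substrate + catalyst → catalyst + target (k2 = 6.7 M⁻¹ min⁻¹)
    catalyst + other conformer → catalyst + isomer of the product (k3 = 36 M⁻¹ min⁻¹)
    crystals ⇌ target, rate k4*(cs4 - [target]) while solid is left; crystals form when [target] > cs4 (cs4 = 1.2 M, k4 = 0.34 min⁻¹)
    precatalyst → catalyst (k5 = 0.012 min⁻¹)

- for target the crystals are counted in
- as a solid, counted per litre of solution: crystals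
- run time (flask): 20 min

- spring: doubling the dissolution coefficient of step 4, all else as stated
- dusk: doubling the amount of precatalyst, all else as stated
- winter: doubling the solubility in step 4, all else as stated

- target and crystals together at 20 min, in percent of the substrate charged
- the change that raises the amount of target and crystals together at 20 min, in percent of the substrate charged most ("none" if none brings more than 2 percentage points) (spring / dusk / winter / none)
- amount of target and crystals together at 20 min, in percent of the substrate charged, after dusk

Two numbers seem at odds. The full charge of precatalyst, taken as catalyst, gives substrate a pseudo-first-order constant of 0.0268 min⁻¹ and so a half-life of 25.9 min, close to the 20 min of the run, yet the reckoning here ends at a few percent.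

The charge is not catalyst from the start: in 20 min, activation at 0.012 min⁻¹ has converted 21.3% of it. The effective time τ is the elapsed time less the converted fraction divided by the activation constant, that is, the minutes of full catalyst charge to which the growing catalyst amounts. Here τ is 2.22 min, a fraction 0.111 of the run.

The conformers relax with a half-life of 2.78 min, shorter than the run, so the statistical zero is their equilibrium, with substrate at 69.9% of the pool. The yield reckoned from constant, τ and share is 4.16%. That is 0.0832 M of target, below the solubility of 1.2 M, so no crystals are expected. The same reckoning with the precatalyst doubled gives 8.32%.

The forecast gives 4% (range 3.7% to 4.4%), dusk as the best change and 7.7% after it, since “Target yield therefore scales almost directly with catalyst”.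

The simulation gives 4.10%, and 7.84% after dusk, a gain of 3.7 percentage points, while spring and winter each gain 0 points.

At 10.0 min in this flask, τ is 0.577 min, which gives 1.08% against 1.18% read. The time allowed is one part of the low yield: this flask left until 200 min reaches 34.6% against 4.10%, which is 32% of what is missing. The neighbour read at 50 min has τ of 12.4 min. Its added τ, with substrate read at a mean of 49.4%, gives 13 points of target beyond the reading at 20 min, against 13 points simulated.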